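The data were computed from invented constants, and the scatter is random.

- At a fixed temperature, the quotient [target]/([substrate][partner]) stops moving once the reversible step has levelled, even while the side step drains the pool. Partner is not read, so it is reckoned from the proposed steps, with the missing percentage taken as side product. The last south reading gives this levelled quotient as 0.0208 /mM.
- The last north-east reading, at twice the partner, reads 0.0210 /mM. The two readings agree, so late target in south and north-east stands under thermodynamic control at 0 °C.

| flask | substrate | partner | temperature | remark | time |
|---|---|---|---|---|---|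
| north | 20 mM | 30 mM | −15 °C | run made earlier |  |
| south | 10 mM | 30 mM | 0 °C | run made earlier |  |
| south-east | 15 mM | 30 mM | −15 °C | run made earlier |  |
| north-east | 20 mM | 60 mM | 0 °C | run made earlier |  |
| ochre | 20 mM | 30.0 mM | 0 °C | everything together at the start | 8.0 h |
| green | 20 mM | 30.0 mM (fed, over 1.5 h) |  | the addition at −20 °C, then warmed to 0 °C; the feed brings no volume worth counting | 8.0 h |
| violet | 20 mM (fed, over 1.5 h) | 30.0 mM | 0 °C | all else is in the flask from the start; the feed brings no volume worth counting | 8.0 h |
| teal | 20 mM | 30.0 mM (fed, over 10 min) | 0 °C | all else is in the flask from the start; the feed brings no volume worth counting | 8.0 h |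

- north (time / h: target / %, substrate / %): 0.833: 4.8, 94.0; 1.33: 8.2, 91.1; 3.00: 15.3, 82.3; 5.00: 21.4, 75.7; 10.0: 30.4, 65.2
- south (time / h: target / %, substrate / %): 0.417: 13.0, 85.7; 0.667: 18.7, 79.9; 1.33: 25.9, 71.2; 2.50: 30.1, 63.4; 5.00: 30.5, 59.1
- south-east (time / h: target / %, substrate / %): 0.833: 4.8, 94.3; 3.00: 15.2, 82.2; 4.00: 18.8, 78.5; 6.00: 24.7, 71.6; 10.0: 30.2, 64.2
- north-east (time / h: target / %, substrate / %): 1.00: 35.7, 55.7; 2.00: 40.9, 46.0; 3.00: 40.1, 42.8; 4.00: 39.1, 41.0; 5.00: 36.8, 40.3

(readings scatter by 0.5 percentage points)

1. which flask leads in amount of target, in percent of the substrate charged ("all alike" within 1.5 percentage points) (ochre / green / violet / teal / all alike)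
2. how much target is there at the end, in percent of the substrate charged: ochre
3. how much target is there at the end, in percent of the substrate charged: green
4. how much target is there at the end, in percent of the substrate charged: violet
5. how much target is there at the end, in percent of the substrate charged: teal

- First extreme, ochre without the side step: the quotient and the charges give target 6.55 mM, or 32.7%.
- Second extreme, the side step holding its start rate throughout: side product grows by 0.156 mM/h late in south. Scaled as [substrate][partner]² to the ochre charges, that becomes 0.768 mM/h. Over 8.0 h the quotient then leaves 3.21 mM of target, or 16.0%.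
- Joining them: at the levelled concentrations of the first extreme, the side step runs at 0.316 mM/h, slower than at the start. Held over 8.0 h, that rate takes 2.53 mM of substrate, and the quotient then leaves 5.10 mM of target, or 25.5%.
- The first south reading gives a forward constant near 0.0104 /mM/h, so levelling takes about 1.13 h. Green still has 6.50 h at 0 °C after its feed, longer than that.
- A delay of the side step taken as the length of the slow feed, 1.5 h, is worth about 1.4 percentage points of target. That is narrowly under the margin of 1.5 points, so the reckoning here expects flasks counted as alike, with the feeds slightly ahead.
- The forecast also says all alike, with ochre 24%, green 25%, violet 24.8% and teal 24.1%, since “every flask sits on the same equilibrium”; its ochre figure lies below the 25.5% reckoned here.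
- The flasks end at 26.2% for ochre, 27.1% for green, 26.7% for violet and 26.3% for teal, so the answer is all alike, with a spread of 0.90 points. Ochre at 8.00 h holds side product 11.1% and partner 67.5% of its own charge. The quotient turns that partner into a ratio [target]/[substrate] of 0.420, and the share of substrate not in side product then divides into target 26.3%.

    substrate + 2 partner → side product (k = 40.0 /M²/h, Ea = 50.0 kJ/mol)
    substrate + partner ⇌ target (K = 20.0 /M, k = 13.0 /M/h, Ea = 69.0 kJ/mol, ΔH = −16.0 kJ/mol)
    crystals ⇌ target, rate k3*(cs3 - [target]) while solid is left; crystals form when [target] > cs3 (solubility = 9.50 mM, k = 0.710 /h)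
    partner → decomposition product (k = 3.10 × 10⁻⁴ /h, Ea = 98.0 kJ/mol)
    (constants at 0 °C)

- A teal flask with 75 mM of partner keeps 69.7% of that charge, so the quotient gives a ratio of 1.08. With side product 40.6%, the same division gives target 30.9%. The computed flask holds 31.8%.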